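**Retrosynthetic overview**
- The target is the C10 acetate of a bicyclic alcohol whose 12-membered ring is closed last, at C10–C11, by an intramolecular Nozaki–Hiyama–Kishi allylation of a 2-(bromomethyl)enone onto a tethered aldehyde; this step also sets C10 and C11 and creates the C12=C18 methylene.
- The bromo aldehyde comes from a coupled enone by Shi epoxidation of the 3Z olefin, Appel bromination at C18 and ozonolysis of a terminal vinyl group.
- The coupled enone is cut at C2–C3 (Negishi sp3–sp2 coupling) into a ring alkyl iodide and a chain (Z)-alkenyl iodide that already carries the 7,8-epoxide.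
- Ring fragment: 4,4-dimethylcyclohex-2-enone → dienone → Rh-catalysed asymmetric vinylation (C1) → vinyl to CH2I → Baylis–Hillman (C18). Chain fragment: allyl bromide plus acetylene, oxirane and propyne units (carboalumination for 7E, carbocupration for 3Z, Shi epoxidation for 7R,8R).
- Ring order: the cyclohexenone is present from the start; then the 7,8-oxirane (step 12), the 3,4-oxirane (step 14), and the 12-membered carbocycle (step 17).

Assumption: atoms are labelled by verticillane numbering (C1 and C11 ring-fusion CH, C15 the CMe2 bridge, C2–C10 the nine-carbon bridge, C12=C18 the methylene, C13 the ketone); the target is then 1R,3R,4S,7R,8R,10R,11S, with a cis 3,4-epoxide, a trans 7,8-epoxide and C2/C10 trans on the six-membered ring.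

**Route**

Step 1
Reactants: 1 4,4-dimethylcyclohex-2-en-1-one
Product: 2 4,4-dimethylcyclohexa-2,5-dien-1-one
Conditions: DDQ (1.3 equiv), 1,4-dioxane, reflux
Reagents that add atoms: none
Why: DDQ dehydrogenation (hydride abstraction from the enol, then proton loss) introduces the second enone double bond, the quaternary carbon blocks aromatisation and no stereocentre is formed.

Step 2
Reactants: 2 4,4-dimethylcyclohexa-2,5-dien-1-one
Product: 3 (5S)-5-ethenyl-4,4-dimethylcyclohex-2-en-1-one
Conditions: CH2=CHBF3K (1.1 equiv), [Rh(cod)2]BF4 (3 mol %), (S)-BINAP (3.3 mol %), toluene/H2O 4:1, 100 °C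
Reagents that add atoms: potassium vinyltrifluoroborate, [K+].C=C[B-](F)(F)F
Why: Hayashi–Miyaura rhodium-catalysed asymmetric 1,4-addition desymmetrises the prochiral dienone, the (S)-BINAP–Rh–vinyl species adding to one enantiotopic β-carbon face (sense assigned by analogy with cyclohex-2-enone; the ligand antipode is used if the sense proves opposite) to set C1, and the product enone is hindered enough to resist a second addition.

Step 3
Reactants: 3 (5S)-5-ethenyl-4,4-dimethylcyclohex-2-en-1-one
Product: 5 (1R)-2,2-dimethyl-5-oxocyclohex-3-ene-1-carbaldehyde, via secondary ozonide 4 (not isolated)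
Conditions: O3, CH2Cl2, −78 °C (Sudan red 7B end-point); Me2S, −78 °C → rt
Reagents that add atoms: ozone, [O-][O+]=O
Why: Ozonolysis (Criegee mechanism) cleaves the electron-rich vinyl group much faster than the electron-poor enone C=C, leaving C2 as the aldehyde carbon without epimerising C1 (the descriptor changes only because of CIP priorities).

Step 4
Reactants: 5 (1R)-2,2-dimethyl-5-oxocyclohex-3-ene-1-carbaldehyde
Product: 6 (5R)-5-(hydroxymethyl)-4,4-dimethylcyclohex-2-en-1-one
Conditions: NaBH(OAc)3 (1.5 equiv), benzene, 50 °C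
Reagents that add atoms: none
Why: Chemoselective hydride reduction, since NaBH(OAc)3 reduces aldehydes but not the conjugated ketone, so C2 becomes CH2OH with C1 untouched.

Step 5
Reactants: 6 (5R)-5-(hydroxymethyl)-4,4-dimethylcyclohex-2-en-1-one
Product: 7 (5R)-5-(iodomethyl)-4,4-dimethylcyclohex-2-en-1-one
Conditions: I2, PPh3, imidazole, CH2Cl2, 0 °C → rt
Reagents that add atoms: iodine, II
Why: Appel-type iodination converts the primary alcohol into the iodide by SN2 displacement of the oxyphosphonium group at the non-stereogenic C2.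

Step 6
Reactants: 7 (5R)-5-(iodomethyl)-4,4-dimethylcyclohex-2-en-1-one
Product: 8 (5R)-2-(hydroxymethyl)-5-(iodomethyl)-4,4-dimethylcyclohex-2-en-1-one
Conditions: 37 % aq. CH2O, DMAP (0.5 equiv), THF/H2O 1:1, rt
Reagents that add atoms: formaldehyde, C=O
Why: Morita–Baylis–Hillman reaction, in which DMAP adds reversibly to C11, the enolate is hydroxymethylated at C12 and DMAP is expelled, placing C18 regiospecifically on the enone α-carbon without touching C1 or the alkyl iodide.

Step 7
Reactants: 9 3-bromoprop-1-ene (allyl bromide)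
Product: 10 pent-1-en-4-yne
Conditions: HC≡CMgBr (0.5 M in THF, 1.2 equiv), CuCl (5 mol %), THF, 0 → 40 °C; fractional distillation
Reagents that add atoms: ethynylmagnesium bromide, C#C[Mg]Br
Why: Copper-catalysed substitution of the allylic bromide by the alkynyl Grignard reagent gives the skipped enyne (SN2 and SN2' paths give the same product) with no stereochemistry involved.

Step 8
Reactants: 10 pent-1-en-4-yne
Product: 12 (1E)-1-iodo-2-methylpenta-1,4-diene, via alkenylalane 11 (not isolated)
Conditions: Me3Al (2 equiv), Cp2ZrCl2 (0.2 equiv), CH2Cl2, 0 °C → rt; then I2, THF, −30 → 0 °C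
Reagents that add atoms: trimethylaluminium, C[Al](C)C; iodine, II
Why: Negishi zirconium-catalysed carboalumination adds Me and Al syn across the terminal alkyne (Me to the internal carbon, the isolated alkene being left alone) and iodinolysis proceeds with retention, fixing the 7E trisubstituted olefin.

Step 9
Reactants: 12 (1E)-1-iodo-2-methylpenta-1,4-diene
Product: 14 (3E)-4-methylhepta-3,6-dien-1-ol, via alkenyllithium 13 (not isolated)
Conditions: t-BuLi (2.1 equiv), Et2O, −78 °C; oxirane (3 equiv), −78 → 0 °C; H2O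
Reagents that add atoms: oxirane, C1CO1
Why: Iodine–lithium exchange with retention of olefin geometry followed by ring opening of oxirane by the alkenyllithium adds C6 and C5 as a CH2CH2OH unit.

Step 10
Reactants: 14 (3E)-4-methylhepta-3,6-dien-1-ol
Product: 15 (4E)-7-bromo-4-methylhepta-1,4-diene
Conditions: CBr4, PPh3, CH2Cl2, 0 °C
Reagents that add atoms: tetrabromomethane, BrC(Br)(Br)Br
Why: Appel bromination of the primary alcohol (SN2 at C5) provides the halide needed for Grignard formation without touching either olefin.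

Step 11
Reactants: 15 (4E)-7-bromo-4-methylhepta-1,4-diene
Product: 19 (1Z,5E)-1-iodo-2,6-dimethylnona-1,5,8-triene, via Grignard reagent 16 (not isolated), via alkylcopper 17 (not isolated), via alkenylcopper 18 (not isolated)
Conditions: Mg, Et2O, rt; CuBr·SMe2 (1 equiv), Et2O/Me2S, −45 °C; propyne (2 equiv), −25 °C; I2, THF, −50 → 0 °C
Reagents that add atoms: propyne, CC#C; iodine, II
Why: Normant carbocupration adds the alkylcopper syn across propyne with the alkyl group on the internal carbon and copper on the terminus, and iodinolysis with retention gives the Z alkenyl iodide in which iodine (the future C2 position) and C5 are cis.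

Step 12
Reactants: 19 (1Z,5E)-1-iodo-2,6-dimethylnona-1,5,8-triene
Product: 20 (2R,3R)-2-[(3Z)-4-iodo-3-methylbut-3-en-1-yl]-3-methyl-3-(prop-2-en-1-yl)oxirane
Conditions: Shi ketone (D-fructose-derived, 0.3 equiv), KHSO5 (as 2KHSO5·KHSO4·K2SO4, 1.4 equiv), K2CO3, Bu4NHSO4 (cat.), MeCN/CH2(OMe)2, aq. Na2B4O7 buffer, 0 °C
Reagents that add atoms: potassium peroxymonosulfate, [K+].[O-]S(=O)(=O)OO
Why: Shi asymmetric epoxidation, in which the chiral dioxirane attacks the electron-rich E trisubstituted olefin through the spiro transition state to give R at the CH carbon (7R,8R in target numbering), while the iodoalkene and the terminal vinyl group react far more slowly.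

Step 13
Reactants: 8 (5R)-2-(hydroxymethyl)-5-(iodomethyl)-4,4-dimethylcyclohex-2-en-1-one; 20 (2R,3R)-2-[(3Z)-4-iodo-3-methylbut-3-en-1-yl]-3-methyl-3-(prop-2-en-1-yl)oxirane
Product: 22 (5R)-2-(hydroxymethyl)-4,4-dimethyl-5-{(2Z)-3-methyl-5-[(2R,3R)-3-methyl-3-(prop-2-en-1-yl)oxiran-2-yl]pent-2-en-1-yl}cyclohex-2-en-1-one, via alkylzinc iodide 21 (not isolated)
Conditions: 8, Zn dust (activated with BrCH2CH2Br/TMSCl), LiCl, THF, 30 °C; then 20, Pd(OAc)2 (3 mol %), SPhos (6 mol %), THF, rt
Reagents that add atoms: none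
Why: Negishi cross-coupling, in which zinc inserts into the C–I bond of 8 (the ketone and free hydroxyl are tolerated by the alkylzinc iodide) and the sp3 zinc reagent couples with the alkenyl iodide under zerovalent palladium with retention of the Z geometry to form C2–C3, the epoxide and terminal alkene being inert.

Step 14
Reactants: 22 (5R)-2-(hydroxymethyl)-4,4-dimethyl-5-{(2Z)-3-methyl-5-[(2R,3R)-3-methyl-3-(prop-2-en-1-yl)oxiran-2-yl]pent-2-en-1-yl}cyclohex-2-en-1-one
Product: 23 (5R)-2-(hydroxymethyl)-4,4-dimethyl-5-{[(2R,3S)-3-methyl-3-{2-[(2R,3R)-3-methyl-3-(prop-2-en-1-yl)oxiran-2-yl]ethyl}oxiran-2-yl]methyl}cyclohex-2-en-1-one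
Conditions: Shi ketone (D-fructose-derived, 0.3 equiv), KHSO5 (as 2KHSO5·KHSO4·K2SO4, 1.4 equiv), K2CO3, Bu4NHSO4 (cat.), MeCN/CH2(OMe)2, aq. Na2B4O7 buffer, 0 °C
Reagents that add atoms: potassium peroxymonosulfate, [K+].[O-]S(=O)(=O)OO
Why: Second Shi epoxidation, where the catalyst again selects the face at the CH terminus of the only remaining electron-rich trisubstituted olefin to give R at C3 and, because the olefin is Z, the cis epoxide (3R,4S), the enone and vinyl group being poor substrates for the electrophilic dioxirane.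

Step 15
Reactants: 23 (5R)-2-(hydroxymethyl)-4,4-dimethyl-5-{[(2R,3S)-3-methyl-3-{2-[(2R,3R)-3-methyl-3-(prop-2-en-1-yl)oxiran-2-yl]ethyl}oxiran-2-yl]methyl}cyclohex-2-en-1-one
Product: 24 (5R)-2-(bromomethyl)-4,4-dimethyl-5-{[(2R,3S)-3-methyl-3-{2-[(2R,3R)-3-methyl-3-(prop-2-en-1-yl)oxiran-2-yl]ethyl}oxiran-2-yl]methyl}cyclohex-2-en-1-one
Conditions: CBr4, PPh3, 2,6-lutidine, CH2Cl2, −20 → 0 °C
Reagents that add atoms: tetrabromomethane, BrC(Br)(Br)Br
Why: Appel bromination of the primary allylic alcohol under buffered, non-acidic conditions leaves both epoxides intact and gives the 2-(bromomethyl)enone needed for allylmetal formation.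

Step 16
Reactants: 24 (5R)-2-(bromomethyl)-4,4-dimethyl-5-{[(2R,3S)-3-methyl-3-{2-[(2R,3R)-3-methyl-3-(prop-2-en-1-yl)oxiran-2-yl]ethyl}oxiran-2-yl]methyl}cyclohex-2-en-1-one
Product: 26 (5R)-2-(bromomethyl)-4,4-dimethyl-5-{[(2R,3S)-3-methyl-3-{2-[(2R,3R)-3-methyl-3-(2-oxoethyl)oxiran-2-yl]ethyl}oxiran-2-yl]methyl}cyclohex-2-en-1-one, via primary ozonide 25 (not isolated)
Conditions: O3 (1.0 equiv, end-point control), acetone/H2O 19:1, 0 °C; used crude
Reagents that add atoms: ozone, [O-][O+]=O
Why: Ozonolysis in aqueous acetone, where water traps the carbonyl oxide so that no sulfide or phosphine reductant (which would alkylate on the allylic bromide) is needed, cleaves the monosubstituted alkene selectively over the electron-poor bromomethyl enone to reveal the C10 aldehyde.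

Step 17
Reactants: 26 (5R)-2-(bromomethyl)-4,4-dimethyl-5-{[(2R,3S)-3-methyl-3-{2-[(2R,3R)-3-methyl-3-(2-oxoethyl)oxiran-2-yl]ethyl}oxiran-2-yl]methyl}cyclohex-2-en-1-one
Product: 28 (1R,3R,4S,7R,8R,10R,11S)-3,4:7,8-diepoxy-10-hydroxyverticill-12(18)-en-13-one, via allylchromium dichloride 27 (not isolated)
Conditions: CrCl2 (8 equiv), 4 Å MS, THF, rt, slow addition of 26 (final 0.002 M); aq. work-up
Reagents that add atoms: none
Why: Intramolecular Nozaki–Hiyama–Kishi (chromium Barbier) allylation closes the 12-membered ring, the allylchromium formed at C18 adding through its ring carbon C11 to the aldehyde in a chair Zimmerman–Traxler transition state in which the new bond forms axially and trans to the equatorial C1 side chain (C11 S, as in cuprate additions to 5-substituted cyclohexenones) and the ring-locked E-type allyl unit gives the anti adduct (C10 R), with the C12=C18 methylene generated at the same time.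

Step 18
Reactants: 28 (1R,3R,4S,7R,8R,10R,11S)-3,4:7,8-diepoxy-10-hydroxyverticill-12(18)-en-13-one
Product: 29 (1R,3R,4S,7R,8R,10R,11S)-10-acetoxy-3,4:7,8-diepoxyverticill-12(18)-en-13-one
Conditions: Ac2O, pyridine, DMAP (cat.), CH2Cl2, 0 °C
Reagents that add atoms: acetic anhydride, CC(=O)OC(C)=O
Why: DMAP-catalysed O-acylation of the secondary C10 alcohol proceeds with retention and leaves the methylene ketone and both epoxides untouched, giving the target.

**Compound list**

1 | 4,4-dimethylcyclohex-2-en-1-one | CC1(C)CCC(=O)C=C1 | starting material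
2 | 4,4-dimethylcyclohexa-2,5-dien-1-one | CC1(C)C=CC(=O)C=C1 | intermediate
3 | (5S)-5-ethenyl-4,4-dimethylcyclohex-2-en-1-one | O=C1C[C@@H](C=C)C(C)(C)C=C1 | intermediate
4 | (5R)-4,4-dimethyl-5-(1,2,4-trioxolan-3-yl)cyclohex-2-en-1-one (secondary ozonide of 3, epimers at the trioxolane carbon) | O=C1C[C@@H](C2OCOO2)C(C)(C)C=C1 | intermediate
5 | (1R)-2,2-dimethyl-5-oxocyclohex-3-ene-1-carbaldehyde | O=C1C[C@@H](C=O)C(C)(C)C=C1 | intermediate
6 | (5R)-5-(hydroxymethyl)-4,4-dimethylcyclohex-2-en-1-one | O=C1C[C@@H](CO)C(C)(C)C=C1 | intermediate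
7 | (5R)-5-(iodomethyl)-4,4-dimethylcyclohex-2-en-1-one | O=C1C[C@@H](CI)C(C)(C)C=C1 | intermediate
8 | (5R)-2-(hydroxymethyl)-5-(iodomethyl)-4,4-dimethylcyclohex-2-en-1-one | O=C1C[C@@H](CI)C(C)(C)C=C1CO | intermediate
9 | 3-bromoprop-1-ene (allyl bromide) | C=CCBr | starting material
10 | pent-1-en-4-yne | C=CCC#C | intermediate
11 | dimethyl[(1E)-2-methylpenta-1,4-dien-1-yl]alumane | C=CC/C(C)=C/[Al](C)C | intermediate
12 | (1E)-1-iodo-2-methylpenta-1,4-diene | C=CC/C(C)=C/I | intermediate
13 | [(1E)-2-methylpenta-1,4-dien-1-yl]lithium | C=CC/C(C)=C/[Li] | intermediate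
14 | (3E)-4-methylhepta-3,6-dien-1-ol | OCC/C=C(C)/CC=C | intermediate
15 | (4E)-7-bromo-4-methylhepta-1,4-diene | BrCC/C=C(C)/CC=C | intermediate
16 | bromo[(3E)-4-methylhepta-3,6-dien-1-yl]magnesium | Br[Mg]CC/C=C(C)/CC=C | intermediate
17 | [(3E)-4-methylhepta-3,6-dien-1-yl]copper (as its MgBr2·SMe2 complex) | [Cu]CC/C=C(C)/CC=C | intermediate
18 | [(1Z,5E)-2,6-dimethylnona-1,5,8-trien-1-yl]copper | [Cu]/C=C(C)\CC/C=C(C)/CC=C | intermediate
19 | (1Z,5E)-1-iodo-2,6-dimethylnona-1,5,8-triene | I/C=C(C)\CC/C=C(C)/CC=C | intermediate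
20 | (2R,3R)-2-[(3Z)-4-iodo-3-methylbut-3-en-1-yl]-3-methyl-3-(prop-2-en-1-yl)oxirane | I/C=C(C)\CC[C@H]1O[C@]1(C)CC=C | intermediate
21 | iodo{[(1R)-4-(hydroxymethyl)-2,2-dimethyl-5-oxocyclohex-3-en-1-yl]methyl}zinc | O=C1C[C@@H](C[Zn]I)C(C)(C)C=C1CO | intermediate
22 | (5R)-2-(hydroxymethyl)-4,4-dimethyl-5-{(2Z)-3-methyl-5-[(2R,3R)-3-methyl-3-(prop-2-en-1-yl)oxiran-2-yl]pent-2-en-1-yl}cyclohex-2-en-1-one | O=C1C[C@@H](C/C=C(C)\CC[C@H]2O[C@]2(C)CC=C)C(C)(C)C=C1CO | intermediate
23 | (5R)-2-(hydroxymethyl)-4,4-dimethyl-5-{[(2R,3S)-3-methyl-3-{2-[(2R,3R)-3-methyl-3-(prop-2-en-1-yl)oxiran-2-yl]ethyl}oxiran-2-yl]methyl}cyclohex-2-en-1-one | O=C1C[C@@H](C[C@H]2O[C@@]2(C)CC[C@H]3O[C@]3(C)CC=C)C(C)(C)C=C1CO | intermediate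
24 | (5R)-2-(bromomethyl)-4,4-dimethyl-5-{[(2R,3S)-3-methyl-3-{2-[(2R,3R)-3-methyl-3-(prop-2-en-1-yl)oxiran-2-yl]ethyl}oxiran-2-yl]methyl}cyclohex-2-en-1-one | O=C1C[C@@H](C[C@H]2O[C@@]2(C)CC[C@H]3O[C@]3(C)CC=C)C(C)(C)C=C1CBr | intermediate
25 | primary ozonide of 24 (terminal CH=CH2 converted into a 1,2,3-trioxolane, epimers at its CH) | O=C1C[C@@H](C[C@H]2O[C@@]2(C)CC[C@H]3O[C@]3(C)CC4COOO4)C(C)(C)C=C1CBr | intermediate
26 | (5R)-2-(bromomethyl)-4,4-dimethyl-5-{[(2R,3S)-3-methyl-3-{2-[(2R,3R)-3-methyl-3-(2-oxoethyl)oxiran-2-yl]ethyl}oxiran-2-yl]methyl}cyclohex-2-en-1-one | O=C1C[C@@H](C[C@H]2O[C@@]2(C)CC[C@H]3O[C@]3(C)CC=O)C(C)(C)C=C1CBr | intermediate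
27 | σ-allylchromium dichloride of 26 (CrCl2 in place of Br on C18, trivalent chromium) | O=C1C[C@@H](C[C@H]2O[C@@]2(C)CC[C@H]3O[C@]3(C)CC=O)C(C)(C)C=C1C[Cr](Cl)Cl | intermediate
28 | (1R,3R,4S,7R,8R,10R,11S)-3,4:7,8-diepoxy-10-hydroxyverticill-12(18)-en-13-one | C=C1C(=O)C[C@H]2C[C@H]3O[C@@]3(C)CC[C@H]3O[C@]3(C)C[C@@H](O)[C@H]1C2(C)C | intermediate
29 | (1R,3R,4S,7R,8R,10R,11S)-10-acetoxy-3,4:7,8-diepoxyverticill-12(18)-en-13-one | C=C1C(=O)C[C@H]2C[C@H]3O[C@@]3(C)CC[C@H]3O[C@]3(C)C[C@@H](OC(C)=O)[C@H]1C2(C)C | target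

**Step count and risks**

Total step count: 18. Longest linear sequence: 12 steps (steps 1–6 then 13–18; the chain branch, steps 7–12 then 13–18, is equally long).

Steps most likely to fail:

Step 2. The β-carbons of the dienone are neopentyl-like, so the rhodium insertion may be slow, and the sense of induction rests on analogy. The fallback sets out from 2 and brings in C2 as a nitromethyl group instead of a vinyl group. Iminium-catalysed Michael addition of nitromethane (9-amino-9-deoxy-epi-cinchona primary amine with PhCO2H, the quinine- or quinidine-derived pseudoenantiomer being chosen for the 5R adduct) gives (5R)-4,4-dimethyl-5-(nitromethyl)cyclohex-2-en-1-one F1. An oxidative Nef reaction (KOH/MeOH to the nitronate, then buffered KHSO5) converts CH2NO2 into CHO and comes back to the route at aldehyde 5.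

Step 6. The conjugate addition of DMAP to C11 is hindered by the adjacent quaternary carbon, and the γ-iodo ketone could close to a cyclopropyl ketone under prolonged basic conditions. The fallback sets out from 7 and replaces the organocatalytic hydroxymethylation by halogenation and cross-coupling. α-Iodination of the enone (I2, pyridine, CH2Cl2) gives (5R)-2-iodo-5-(iodomethyl)-4,4-dimethylcyclohex-2-en-1-one F2. Stille coupling of the alkenyl iodide with Bu3SnCH2OH (Pd(PPh3)4, dioxane, 80 °C; the unactivated alkyl iodide does not undergo oxidative addition under these conditions) comes back at 8.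

Step 17. The β,γ-epoxy aldehyde and the bromomethyl enone are both sensitive to the Lewis-acidic chromium salts, and oligomerisation competes with ring closure. The fallback sets out from 23 and closes the same bond by catalytic umpolung of a stable allylic acetate, so that no bromo aldehyde is ever handled. Acetylation (Ac2O, pyridine) gives [(4R)-3,3-dimethyl-4-{[(2R,3S)-3-methyl-3-{2-[(2R,3R)-3-methyl-3-(prop-2-en-1-yl)oxiran-2-yl]ethyl}oxiran-2-yl]methyl}-6-oxocyclohex-1-en-1-yl]methyl acetate F3. The same aqueous-acetone ozonolysis gives [(4R)-3,3-dimethyl-4-{[(2R,3S)-3-methyl-3-{2-[(2R,3R)-3-methyl-3-(2-oxoethyl)oxiran-2-yl]ethyl}oxiran-2-yl]methyl}-6-oxocyclohex-1-en-1-yl]methyl acetate F4. Slow addition of F4 to Pd(PPh3)4 (5 mol %) and InI in THF generates a π-allylpalladium species that is reduced to an allylindium, which adds through C11 to the aldehyde and comes back at 28.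

**Further compounds**

F1 | step 2 | (5R)-4,4-dimethyl-5-(nitromethyl)cyclohex-2-en-1-one | O=C1C[C@@H](C[N+](=O)[O-])C(C)(C)C=C1
F2 | step 6 | (5R)-2-iodo-5-(iodomethyl)-4,4-dimethylcyclohex-2-en-1-one | O=C1C[C@@H](CI)C(C)(C)C=C1I
F3 | step 17 | [(4R)-3,3-dimethyl-4-{[(2R,3S)-3-methyl-3-{2-[(2R,3R)-3-methyl-3-(prop-2-en-1-yl)oxiran-2-yl]ethyl}oxiran-2-yl]methyl}-6-oxocyclohex-1-en-1-yl]methyl acetate | O=C1C[C@@H](C[C@H]2O[C@@]2(C)CC[C@H]3O[C@]3(C)CC=C)C(C)(C)C=C1COC(C)=O
F4 | step 17 | [(4R)-3,3-dimethyl-4-{[(2R,3S)-3-methyl-3-{2-[(2R,3R)-3-methyl-3-(2-oxoethyl)oxiran-2-yl]ethyl}oxiran-2-yl]methyl}-6-oxocyclohex-1-en-1-yl]methyl acetate | O=C1C[C@@H](C[C@H]2O[C@@]2(C)CC[C@H]3O[C@]3(C)CC=O)C(C)(C)C=C1COC(C)=O
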